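**Plan**

- Retrosynthesis: the C2=C3 enone of the cyclohexenone (ring A) is traced back to a C1=C2 silyl enol ether (Saegusa–Ito oxidation). Ring A is then cut at C3–C4 and C5–C6 in one stroke, into a C4–C5 vicinal ketol and a 2-silyloxybutadiene (C6–C1–C2–C3).
- Enabling feature: C4 and C5 of ring A are adjacent carbinol carbons (cis-diol, secondary and tertiary), i.e. a 1,2-dicarbonyl unit at a lower oxidation level. Each can therefore accept one terminus of a diene in a ruthenium-catalysed transfer-hydrogenative [4+2] cycloaddition at the ketol oxidation level, redox-neutral and without protecting the diol.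
- Forward: oleoyl chloride is homologated by one carbon to the hydroxymethyl ketone (its carbonyl carbon becomes C5; the Z-alkene comes unchanged from oleic acid). Methyl vinyl ketone gives the silyloxydiene, the cycloaddition builds ring A, and oxidation of the enol ether gives the enone.
- Stereochemistry: C4 is set by the chiral bisphosphine on ruthenium (face of the transient aldehyde). C5 is relayed from C4 through the ruthenium diolate chelate (cis). The silyl enol ether left by the diene fixes the position of the enone.

Key step: step 3

Assumption: the sense of induction of the MeO-BIPHEP–ruthenium catalyst cannot be predicted with certainty; the ligand antipode that furnishes the adduct as drawn is the one taken.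

**Step 1**
Reactants: 1 oleoyl chloride ((Z)-octadec-9-enoyl chloride); 2 tris(trimethylsilyloxy)ethylene
Product: 5 (Z)-1-hydroxynonadec-10-en-2-one, via trimethylsilyl (Z)-3-oxo-2-(trimethylsilyloxy)icos-11-enoate 3 (not isolated), via (Z)-2-hydroxy-3-oxoicos-11-enoic acid 4 (not isolated)
Conditions: 2 (2.2 equiv), neat, 95 °C; then 0.6 M aq. HCl, dioxane, 85 °C
Reagents that add atoms: none
Why: C-acylation of the ketene tris(silyl) acetal by the acid chloride, then acid hydrolysis and decarboxylation of the α-hydroxy-β-keto acid, is the established one-carbon homologation of acid chlorides to hydroxymethyl ketones; it should leave the isolated Z-alkene untouched and creates no stereocentre.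

**Step 2**
Reactants: 6 methyl vinyl ketone (but-3-en-2-one)
Product: 7 2-(tert-butyldimethylsilyloxy)buta-1,3-diene
Conditions: TBSOTf, Et3N, Et2O, 0 °C
Reagents that add atoms: tert-butyldimethylsilyl trifluoromethanesulfonate (TBSOTf), CC(C)(C)[Si](C)(C)OS(=O)(=O)C(F)(F)F
Why: Soft enolisation of the enone with a silyl triflate and an amine base (standard silyl enol ether formation) should give the cross-conjugated 2-silyloxydiene, the bulky silyl group being chosen to survive step 3; no stereocentre is formed.

**Step 3**
Reactants: 5 (Z)-1-hydroxynonadec-10-en-2-one; 7 2-(tert-butyldimethylsilyloxy)buta-1,3-diene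
Product: 9 (1S,2R)-5-[(tert-butyldimethylsilyl)oxy]-1-[(Z)-heptadec-8-en-1-yl]cyclohex-4-ene-1,2-diol, via (Z)-2-oxononadec-10-enal 8 (not isolated)
Conditions: Ru3(CO)12 (2 mol %), MeO-BIPHEP (6 mol %; one enantiomer, selected to furnish the (1S,2R)-diol), 7 (1.5 equiv), toluene, 120 °C, sealed tube, argon
Reagents that add atoms: none
Why: Proposed new method: zerovalent ruthenium should dehydrogenate ketol 5 to the vicinal ketoaldehyde 8, whose aldehyde C=O undergoes oxidative coupling with the unsubstituted vinyl terminus of diene 7 (C3–C4 bond) to give a 2-silyloxyallyl ruthenium alkoxide; this allyl then adds through its CH2 terminus to the neighbouring ketone inside the chelate (C5–C6 bond), and the ruthenium diolate is released by hydrogen transfer from the next molecule of 5, so the process is redox-neutral. The closest known reaction type is the Ru3(CO)12/bisphosphine-catalysed transfer-hydrogenative [4+2] cycloaddition of 1,2-diols, α-ketols and 1,2-diones with butadiene, isoprene or myrcene, which has not been shown with a 2-silyloxydiene, with a ketol ending in a primary carbinol, or with a chiral ligand; MeO-BIPHEP is the configurationally stable congener of the BIPHEP ligand used there. Ring A, the only ring formed, closes as a 6-exo-trig carbonyl allylation on the ruthenium template. The configuration at C4 is set by the face of the aldehyde exposed by the chiral bisphosphine-bound metal in the oxidative coupling, and that at C5 follows from it because both oxygens stay bound to one ruthenium atom, so only the cis-fused five-membered diolate, hence the cis-diol, can form. The step needs regiocontrol (silyloxy carbon 1,3 to the tertiary carbinol), which rests on first coupling at the less hindered, more electrophilic aldehyde and at the diene terminus remote from the 2-substituent (as isoprene couples in this catalysis), and chemoselectivity over the isolated Z-alkene, which cannot chelate and is not a partner for oxidative coupling.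

**Step 4**
Reactants: 9 (1S,2R)-5-[(tert-butyldimethylsilyl)oxy]-1-[(Z)-heptadec-8-en-1-yl]cyclohex-4-ene-1,2-diol
Product: 10 (4R,5S)-5-[(Z)-heptadec-8-en-1-yl]-4,5-dihydroxycyclohex-2-en-1-one
Conditions: Pd(OAc)2 (1.1 equiv), MeCN, 25–40 °C
Reagents that add atoms: none
Why: Saegusa–Ito oxidation: the regiodefined silyl enol ether should be converted into the palladium enolate at C2, and β-hydride elimination from C3 then gives the C2=C3 enone without touching the C4 and C5 stereocentres, so the enol ether from step 3 serves both as regiochemical marker and as enone precursor.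

**Compound list**

1 | oleoyl chloride, (Z)-octadec-9-enoyl chloride | CCCCCCCC/C=C\CCCCCCCC(=O)Cl | starting material
2 | tris(trimethylsilyloxy)ethylene | C[Si](C)(C)OC=C(O[Si](C)(C)C)O[Si](C)(C)C | starting material
3 | trimethylsilyl (Z)-3-oxo-2-(trimethylsilyloxy)icos-11-enoate (racemic at C2) | CCCCCCCC/C=C\CCCCCCCC(=O)C(O[Si](C)(C)C)C(=O)O[Si](C)(C)C | intermediate
4 | (Z)-2-hydroxy-3-oxoicos-11-enoic acid (racemic at C2) | CCCCCCCC/C=C\CCCCCCCC(=O)C(O)C(=O)O | intermediate
5 | (Z)-1-hydroxynonadec-10-en-2-one | CCCCCCCC/C=C\CCCCCCCC(=O)CO | intermediate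
6 | methyl vinyl ketone, but-3-en-2-one | CC(=O)C=C | starting material
7 | 2-(tert-butyldimethylsilyloxy)buta-1,3-diene | C=CC(=C)O[Si](C)(C)C(C)(C)C | intermediate
8 | (Z)-2-oxononadec-10-enal | CCCCCCCC/C=C\CCCCCCCC(=O)C=O | intermediate
9 | (1S,2R)-5-[(tert-butyldimethylsilyl)oxy]-1-[(Z)-heptadec-8-en-1-yl]cyclohex-4-ene-1,2-diol | CCCCCCCC/C=C\CCCCCCC[C@]1(O)CC(O[Si](C)(C)C(C)(C)C)=CC[C@H]1O | intermediate
10 | (4R,5S)-5-[(Z)-heptadec-8-en-1-yl]-4,5-dihydroxycyclohex-2-en-1-one | CCCCCCCC/C=C\CCCCCCC[C@]1(O)CC(=O)C=C[C@H]1O | target

**Step count and risks**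

Total steps: 4 (two convergent branches, 1 → 5 and 6 → 7). Longest linear sequence: 3 steps (1 → 5 → 9 → 10).

Steps most likely to fail:

1. Step 3. Possible failures:
   - no turnover, because the silyl enol ether diene or the transient ketoaldehyde is diverted (silyl transfer to the hydroxyl groups, decarbonylation);
   - coupling with the opposite regiochemistry;
   - further hydrogen-transfer oxidation or epimerisation of the secondary carbinol of the adduct;
   - isomerisation of the Z-alkene by ruthenium hydrides;
   - poor facial selectivity.

   Fallback, from 5 back to 10 (step 4 is then not needed): the same two bonds would be made by two known aldol events.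
   - Commercial ethyl (2-methyl-1,3-dioxolan-2-yl)acetate is reduced with diisobutylaluminium hydride (CH2Cl2, −78 °C) to 2-(2-methyl-1,3-dioxolan-2-yl)acetaldehyde F1.
   - Ketol 5 and this aldehyde are joined in the syn-selective direct aldol reaction catalysed by O-tert-butyl-L-threonine (N-methylpyrrolidone, 4 °C). By the Z-enamine model of primary amino acid catalysis, this enantiomer is expected to set the R centre next to the ketone. The product is (2S,3R,12Z)-2,3-dihydroxy-1-(2-methyl-1,3-dioxolan-2-yl)henicos-12-en-4-one F2; the configuration of its second carbinol is lost later.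
   - Pyridinium p-toluenesulfonate in acetone/water unmasks the methyl ketone to give (4S,5R,14Z)-4,5-dihydroxytricos-14-ene-2,6-dione F3.
   - Pyrrolidine/AcOH (THF, 0–25 °C) closes the ring by intramolecular aldol addition of the methyl ketone to the C5 ketone. This gives (3S,4R,5S)-3-[(Z)-heptadec-8-en-1-yl]-3,4,5-trihydroxycyclohexan-1-one F4, the diastereomer with the long chain and both secondary hydroxyls equatorial, which should be favoured under reversible aldol conditions. E1cB loss of water from its β-hydroxy ketone then gives 10.

2. Step 4. Possible failures: sluggish oxidation of the bulky silyl enol ether; palladium hydride-mediated migration or Z/E isomerisation of the chain alkene; oxidation of the allylic carbinol; acid-promoted loss of the tertiary hydroxyl leading to aromatisation.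

   Fallback, from 9 back to 10: the enol ether is selenenylated regiospecifically with PhSeCl (CH2Cl2, −78 °C) to give (4R,5S)-5-[(Z)-heptadec-8-en-1-yl]-4,5-dihydroxy-2-(phenylselanyl)cyclohexan-1-one F5. Oxidation with H2O2/pyridine (CH2Cl2, 0 °C) gives the selenoxide, (4R,5S)-5-[(Z)-heptadec-8-en-1-yl]-4,5-dihydroxy-2-(phenylseleninyl)cyclohexan-1-one F6, which undergoes syn-elimination toward C3 to give 10.

3. Step 1. Possible failures: ketene formation or incomplete C-acylation of the enolisable acid chloride; hydrochlorination or Z/E isomerisation of the alkene during the hot acidic decarboxylation.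

   Fallback, from 1 back to 5: acylation of diazomethane (CH2N2, Et3N, Et2O, 0 °C; the first stage of the Arndt–Eistert sequence) gives (Z)-1-diazononadec-10-en-2-one F7. Acid-catalysed hydrolysis of the diazoketone (aq. H2SO4, dioxane, 60 °C) then gives 5 with loss of nitrogen.

**Further compounds**

F1 | step 3 | 2-(2-methyl-1,3-dioxolan-2-yl)acetaldehyde | CC1(CC=O)OCCO1
F2 | step 3 | (2S,3R,12Z)-2,3-dihydroxy-1-(2-methyl-1,3-dioxolan-2-yl)henicos-12-en-4-one | CCCCCCCC/C=C\CCCCCCCC(=O)[C@H](O)[C@@H](O)CC1(C)OCCO1
F3 | step 3 | (4S,5R,14Z)-4,5-dihydroxytricos-14-ene-2,6-dione | CCCCCCCC/C=C\CCCCCCCC(=O)[C@H](O)[C@@H](O)CC(C)=O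
F4 | step 3 | (3S,4R,5S)-3-[(Z)-heptadec-8-en-1-yl]-3,4,5-trihydroxycyclohexan-1-one | CCCCCCCC/C=C\CCCCCCC[C@]1(O)CC(=O)C[C@H](O)[C@H]1O
F5 | step 4 | (4R,5S)-5-[(Z)-heptadec-8-en-1-yl]-4,5-dihydroxy-2-(phenylselanyl)cyclohexan-1-one (mixture at C2) | CCCCCCCC/C=C\CCCCCCC[C@]1(O)CC(=O)C([Se]c2ccccc2)C[C@H]1O
F6 | step 4 | (4R,5S)-5-[(Z)-heptadec-8-en-1-yl]-4,5-dihydroxy-2-(phenylseleninyl)cyclohexan-1-one (mixture at C2 and Se) | CCCCCCCC/C=C\CCCCCCC[C@]1(O)CC(=O)C([Se](=O)c2ccccc2)C[C@H]1O
F7 | step 1 | (Z)-1-diazononadec-10-en-2-one | CCCCCCCC/C=C\CCCCCCCC(=O)C=[N+]=[N-]
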